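Numbers refer to the compound list after the steps. Flavanone atoms carry plain locants (rings A, B, C); flavone atoms carry doubly primed locants (benzo ring D, aryl ring E with oxygen O4‴).

## The problem

Target 20 is a biflavonoid: C3 of a naringenin-type flavanone (rings A, B, C) is bonded to C8″ of an apigenin-type flavone (rings D, E), and of six phenolic oxygens only O7″ carries a hydrogen sulfate. The C3–C8″ bond joins a stereogenic sp3 carbon to an arene carbon flanked by O7″ and the pyranone oxygen, so direct substitution at C3 is not a realistic way to make it. Ring C holds two adjacent stereocentres, C2 (R, bearing ring B) and C3 (S), in a trans relationship. Once the C4 ketone exists, C3 is enolisable but settles in the diequatorial trans arrangement, so C2 controls C3. C2 is controlled only by the step that sets it, and base would erase both centres through β-elimination of the ring A phenoxide and reclosure. The aryl sulfate monoester does not tolerate acid and must sit on one oxygen only, so the sulfate site has to be singled out early and the end of the route has to be neutral and reductive. The enabling feature appears when the C4 carbonyl is removed: ring C is then a 2,3-trans-diarylchroman whose O1–C2 and C3–C4 bonds are the two new bonds of a [4+2] union between an ortho-quinone methide of ring A (O1, C8a, C4a, C4) and the E-alkene C2=C3 that links ring B to C8″. The oxygen donors O1, O5 and O7, all ortho or para to C4a, make that methide easy to form and later make C4–H the best hydride donor for reoxidation, but they also make the open ring A positions nucleophilic, which the plan must keep in check.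

## Retrosynthesis

**20 ⇒ 19 ⇒ 18 (unmasking).** The last operations cut five benzyl–oxygen bonds, one aryl–bromine bond and the trichloroethyl–oxygen bond of a sulfate diester. Hydrogen on palladium removes the benzyl ethers and the bromine together, and zinc fragments the trichloroethyl ester; both are near neutral, as the sulfate monoester and the enolisable flavanone require. The neighbouring choice, sulfating a free O7″ late, would need one more orthogonal protecting group and its removal by acid or fluoride next to the flavanone, and would forgo the service the diester does in the key step. Zinc has to come first, because palladium would remove chlorine atoms singly and leave esters that no longer fragment. Compound 18 differs from 20 only in masking groups, so these steps are asked for chemoselectivity alone.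

**18 ⇒ 17 ⇒ 16 (oxidation level of C4).** No skeletal bond is cut; the carbonyl is taken back to alcohol 17 and then to the methylene compound 16. In 16 the C3 centre is no longer enolisable and ring C is a plain chroman, which opens the structure to cycloaddition. Bringing C4 in as an acyl carbon instead would demand C-acylation of ring A or an aryne insertion followed by a basic ring closure. The forward oxidation must take hydride from C4 and not from C2, and must leave five benzyl ethers alone.

**16 ⇒ 4 + 14 (key disconnection, through methide 15).** O1–C2 and C3–C4 are cut together. This removes ring C and both stereocentres, and it replaces the hindered sp3–sp2 bond C3–C8″ by an alkene–arene bond that cross-coupling can make. A direct cut at C3–C8″ (arylation of a flavanone enolate at a di-ortho-substituted arene) offers no comparable simplification and puts an epimerisable centre under base. The forward reaction must deliver: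
- the methide carbon to the alkene carbon that carries ring D;
- reaction at the alkene in preference to arene nucleophiles;
- the trans ring;
- one enantioface.

Three spectator choices serve this:
- **Sulfate diester on O7″ before the step.** A free ortho hydroxyl would make ring D the directing donor (the ortho-hydroxystyrene polarity, giving the wrong regiochemistry) and could add to the alkene under acid. As the trichloroethyl diester it is an acceptor and a bystander.
- **Bromine at the future C8.** It occupies the ring A position that dominates electrophilic substitution of 5,7-dialkoxyflavans, lowers the nucleophilicity of the remaining position C6, raises the electrophilicity of the methide, and leaves in the final hydrogenolysis. A second bromine at C6 is avoided because it would twist the O7 benzyl ether out of conjugation and weaken the C4–H hydride donor needed afterwards.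
- **Benzyl ethers on all other oxygens.**

**14 ⇒ 11 + 13; 11 ⇒ 10 ⇒ 8 + 9.** The S–O7″ bond is cut first, giving phenol 11 and chlorosulfate 13 (from 12 and sulfuryl chloride). With O7″ masked as its methoxymethyl ether (10), the bond between C8″ and the alkene carbon is cut in the Heck sense to iodide 8 and commercial styrene 9. A Wittig-type cut at the C=C bond would need an 8-formylflavone, which is not available with comparable regiocontrol. Sulfation follows the coupling because zerovalent palladium and hot amine threaten the trichloromethyl group. The coupling must give the E-alkene at a di-ortho-substituted aryl iodide.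

**8 ⇒ 7 ⇒ 6 ⇒ 5.** The C8″–I bond, two benzyl–oxygen bonds and the O7″ acetal bond are cut, back to apigenin 5. The order follows the substrate. O7″–H is the most acidic hydroxyl and takes the methoxymethyl group first. The remaining two hydroxyls are then benzylated. Iodination comes last, because a free 5-hydroxyl directs halogen to C6″ whereas the 5,7-dialkoxy pattern directs it to C8″. The methoxymethyl ether marks the future sulfate site and is the one group that mild acid removes beside benzyl ethers.

**4 ⇒ 3 ⇒ 2 ⇒ 1.** The benzylic C–H (reduction), the C–Br bond and two benzyl–oxygen bonds are cut, back to 2,4,6-trihydroxybenzaldehyde 1. The formyl group does three jobs: it leaves one ortho hydroxyl unalkylated through chelation, limits bromination to one position, and becomes the methide carbon C4.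

## Roads not taken

**Alternative 1:** The cut is at C2–C(ring B) and C3–C8″, with ring C left open.
- **Key step:** pinacol (Z)-3-(tert-butyldimethylsilyloxy)prop-1-enylboronate A1 and 4-benzyloxyphenyllithium A2 are combined, and the resulting boronate meets 8-bromoflavone A3 under Pd(OAc)2 and a chiral MandyPhos ligand. Ring B migrates from boron to carbon as C8″ bonds to the neighbouring carbon, giving secondary boronate A4.
- **Merits:** both stereocentres are set in one catalytic step of a reaction class with a developed ligand set, stereospecifically from the alkene geometry. In stereochemical precedent this road is stronger than the chosen one.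
- **Weak points:** β-substituted alkenylboronates are the slow substrates of this coupling, and the electrophile is a di-ortho-substituted aryl bromide. A4 still lacks rings A and C. After the key step the C–B bond must be oxidised, the silyloxymethyl carbon raised to an acyl group and joined to ring A, and O1 closed onto a para-alkoxybenzylic carbinol that ionises easily, which puts C2 at risk. The silyl ether must then be exchanged for sulfate.
- **Comparison:** the chosen plan sets against the better precedent that its key step closes ring C, delivers the whole skeleton with the masked sulfate in place, and needs catalyst control at C3 only.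

**Alternative 2:** The cut is at O1–C8a and C4–C4a, with ring A entering as an aryne.
- **Key step:** CsF releases the aryne from 3,5-bis(benzyloxy)-2-(trimethylsilyl)phenyl triflate A6. The alkoxide of β-hydroxy imide A5 adds through oxygen, and the aryl anion attacks the imide carbonyl and expels the oxazolidinone, giving flavanone A7.
- **Merits:** C4 arrives as the ketone, so no redox relay is needed. The stereocentres come from aldol technology. The 3-alkoxy group of the aryne steers the oxygen to the correct carbon. A cis adduct would correct itself at C3 once the ring is closed. In redox economy and stereochemical pedigree this road is better than the chosen one.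
- **Weak points:** the nucleophile is the alkoxide of an aldol adduct of an aromatic aldehyde with an α-aryl acyl unit, which is an ideal retro-aldol substrate. The doubly activated C3–H can also quench the aryl anion. A7 carries a methoxymethyl ether where the sulfate belongs, so acid deprotection on the flavanone, sulfation and hydrogenolysis follow.
- **Comparison:** the chosen plan sets against it a non-basic key step in which no centre is epimerisable when formed, and a sulfate that is already in place.

**Alternative 3:** The cut is at C4a–C5, with ring A built last by Claisen condensation on a finished ring C.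
- **Key step:** Mg(OMe)2 in methanol enolises the side chain of dihydropyranone keto ester A8, C4a attacks the ester carbon, and ring A closes and aromatises to flavanone A9.
- **Merits:** it mirrors polyketide folding. Ring A appears with free hydroxyls, which saves two benzyl ethers and the C4 oxidation. The key step itself need not be stereoselective. In protecting-group economy it is the leanest on paper.
- **Weak points:** A8 already holds the whole stereochemical problem, and no short way to it is apparent. Under basic methoxide the pyranone ring can open by β-elimination, C3 can epimerise, and an aldol mode of closure competes. Decisively for this target, A9 has free O5 and O7 on ring A, so after loss of the methoxymethyl group the flavone O7″ cannot be sulfated selectively against the flavanone O7 without reprotection.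
- **Comparison:** the chosen plan has a less precedented key step but simple precursors (three and six steps) and a hydroxyl pattern in which the sulfate site is never ambiguous.

Key step: step 11

Remark: the target is read as (2R,3S), 2,3-trans, and is delivered as the drawn hydrogen sulfate after a final proton exchange, although it is best stored as a salt.
Remark: which antipode of the chiral acid leads to the (2R,3S) series cannot be predicted; the (R) acid is written and the (S) acid is used if the sense proves opposite.

## Steps

Step 1
Reactants: 1 2,4,6-trihydroxybenzaldehyde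
Product: 2 2,4-bis(benzyloxy)-6-hydroxybenzaldehyde
Conditions: BnBr (2.05 equiv), K2CO3, DMF, 0 °C to rt
Reagents that add atoms: benzyl bromide, BrCc1ccccc1
Why: Williamson etherification; the para hydroxyl and one ortho hydroxyl are alkylated, while the last ortho hydroxyl is held by its hydrogen bond to the formyl oxygen and should remain when two equivalents are used.

Step 2
Reactants: 2 2,4-bis(benzyloxy)-6-hydroxybenzaldehyde
Product: 3 4,6-bis(benzyloxy)-3-bromo-2-hydroxybenzaldehyde
Conditions: NBS (1.0 equiv), CH2Cl2, −10 to 0 °C
Reagents that add atoms: N-bromosuccinimide, O=C1CCC(=O)N1Br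
Why: Electrophilic aromatic bromination; chelated 2-hydroxy-4,6-dialkoxy aryl carbonyl compounds take up halogen at the less hindered position next to the free hydroxyl, and the formyl group should stop the reaction at monobromination.

Step 3
Reactants: 3 4,6-bis(benzyloxy)-3-bromo-2-hydroxybenzaldehyde
Product: 4 3,5-bis(benzyloxy)-2-bromo-6-(hydroxymethyl)phenol
Conditions: NaBH4, THF–MeOH, 0 °C; pH 7 buffer work-up
Reagents that add atoms: none
Why: Borohydride reduction of the aldehyde; the salicyl alcohol is acid-sensitive and is used promptly without chromatography on acidic silica.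

Step 4
Reactants: 5 apigenin
Product: 6 5-hydroxy-2-(4-hydroxyphenyl)-7-(methoxymethoxy)-4H-chromen-4-one
Conditions: MOMCl (1.05 equiv), K2CO3 (1.05 equiv), DMF, 0 °C
Reagents that add atoms: chloromethyl methyl ether, COCCl
Why: O-alkylation under base limitation; the 7-hydroxyl, para to the pyranone carbonyl, is the most acidic phenol and the 5-hydroxyl is chelated, so one equivalent of base should direct the acetal to O7″, with the 4‴,7″-diether as a separable by-product.

Step 5
Reactants: 6 5-hydroxy-2-(4-hydroxyphenyl)-7-(methoxymethoxy)-4H-chromen-4-one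
Product: 7 5-(benzyloxy)-2-[4-(benzyloxy)phenyl]-7-(methoxymethoxy)-4H-chromen-4-one
Conditions: BnBr (3 equiv), K2CO3, nBu4NI (cat.), DMF, 70 °C
Reagents that add atoms: benzyl bromide, BrCc1ccccc1
Why: Williamson etherification; the chelated 5-hydroxyl needs heat and excess reagent, and the methoxymethyl ether is stable to base.

Step 6
Reactants: 7 5-(benzyloxy)-2-[4-(benzyloxy)phenyl]-7-(methoxymethoxy)-4H-chromen-4-one
Product: 8 5-(benzyloxy)-2-[4-(benzyloxy)phenyl]-8-iodo-7-(methoxymethoxy)-4H-chromen-4-one
Conditions: NIS (1.15 equiv), DMF, rt to 50 °C, dark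
Reagents that add atoms: N-iodosuccinimide, O=C1CCC(=O)N1I
Why: Electrophilic aromatic iodination; in 5,7-dialkoxyflavones C8″ is the preferred site because C6″ lies between two alkoxy groups, and the neutral reagent spares the acetal.

Step 7
Reactants: 8 5-(benzyloxy)-2-[4-(benzyloxy)phenyl]-8-iodo-7-(methoxymethoxy)-4H-chromen-4-one; 9 4-benzyloxystyrene
Product: 10 5-(benzyloxy)-2-[4-(benzyloxy)phenyl]-8-[(E)-2-(4-benzyloxyphenyl)ethenyl]-7-(methoxymethoxy)-4H-chromen-4-one
Conditions: Pd(OAc)2 (5 mol %), P(o-tol)3, Et3N, DMF, 95 °C
Reagents that add atoms: none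
Why: Mizoroki–Heck reaction; oxidative addition of the aryl iodide to zerovalent palladium, syn insertion at the terminal alkene carbon and syn β-hydride elimination should give the E-stilbene, with the acetal keeping a free ortho phenoxide away from the metal.

Step 8
Reactants: 10 5-(benzyloxy)-2-[4-(benzyloxy)phenyl]-8-[(E)-2-(4-benzyloxyphenyl)ethenyl]-7-(methoxymethoxy)-4H-chromen-4-one
Product: 11 5-(benzyloxy)-2-[4-(benzyloxy)phenyl]-8-[(E)-2-(4-benzyloxyphenyl)ethenyl]-7-hydroxy-4H-chromen-4-one
Conditions: 3 M aq. HCl, MeOH–THF, 40 °C
Reagents that add atoms: none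
Why: Acid-catalysed acetal exchange; the benzyl ethers and the stilbene should tolerate dilute acid at this temperature, and the reaction is stopped at full conversion so that the freed phenol does not add to the alkene.

Step 9
Reactants: 12 2,2,2-trichloroethanol
Product: 13 2,2,2-trichloroethyl chlorosulfate
Conditions: SO2Cl2, pyridine, Et2O, −78 °C to rt
Reagents that add atoms: sulfuryl chloride, ClS(Cl)(=O)=O
Why: O-sulfurylation of the alcohol with sulfuryl chloride, the standard preparation of this reagent for masked aryl sulfates.

Step 10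
Reactants: 11 5-(benzyloxy)-2-[4-(benzyloxy)phenyl]-8-[(E)-2-(4-benzyloxyphenyl)ethenyl]-7-hydroxy-4H-chromen-4-one; 13 2,2,2-trichloroethyl chlorosulfate
Product: 14 5-(benzyloxy)-2-[4-(benzyloxy)phenyl]-8-[(E)-2-(4-benzyloxyphenyl)ethenyl]-4-oxo-4H-chromen-7-yl 2,2,2-trichloroethyl sulfate
Conditions: Et3N, DMAP (cat.), THF, 0 °C to rt
Reagents that add atoms: none
Why: Sulfuryl transfer to the only free phenol with nucleophilic catalysis by DMAP; the resulting sulfate diester is stable to acid and oxidants and is cleaved later by zinc.

Step 11
Reactants: 4 3,5-bis(benzyloxy)-2-bromo-6-(hydroxymethyl)phenol; 14 5-(benzyloxy)-2-[4-(benzyloxy)phenyl]-8-[(E)-2-(4-benzyloxyphenyl)ethenyl]-4-oxo-4H-chromen-7-yl 2,2,2-trichloroethyl sulfate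
Product: 16 5-(benzyloxy)-2-[4-(benzyloxy)phenyl]-8-{(2R,3S)-5,7-bis(benzyloxy)-2-[4-(benzyloxy)phenyl]-8-bromo-3,4-dihydro-2H-chromen-3-yl}-4-oxo-4H-chromen-7-yl 2,2,2-trichloroethyl sulfate, via bromo ortho-quinone methide 15 (not isolated)
Conditions: (R)-3,3′-bis(2,4,6-triisopropylphenyl)-1,1′-binaphthyl-2,2′-diyl hydrogen phosphate (10 mol %), 5 Å molecular sieves, toluene, 25 °C, dark; 4 (2 equiv) added over 12 h
Reagents that add atoms: none
Why: Proposed new method: the acid protonates the benzylic hydroxyl of 4, water leaves, and the hydrogen-bonded methide 15 (or its contact ion pair with the chiral phosphate) is attacked at its CH2 carbon by the alkene carbon of 14 that carries the flavone, so that C3–C4 forms first while positive charge builds on the carbon bearing ring B, where the para-benzyloxyphenyl group stabilises it, and the ring A oxygen then closes O1–C2 in an asynchronous concerted or fast stepwise inverse-demand oxa-Diels–Alder reaction. The closest known reaction type is the Brønsted-acid-catalysed [4+2] cycloaddition of in situ ortho-quinone methides with styrenes and 1-arylpropenes to 2-arylchromans, which is enantioselective with chiral phosphoric acids when the alkene carries a hydrogen-bond donor; a donor-free stilbene with an unsubstituted methide has not been shown. Ring C closes as the six-membered ring of a [4π+2π] union (if stepwise, by 6-endo capture of the C2 benzylic cation by the ring A oxygen). C3 is set by which alkene face meets the methide inside the pocket of the phosphate bound to the methide oxygen, which is catalyst control; C2 follows from C3 because suprafacial addition to the E-alkene gives the trans ring, and because a stepwise or reversible O1–C2 closure ends in the diequatorial trans chroman without touching C3. The step needs regioselectivity, secured by donor ring B against ring D, which is twisted out of conjugation by its two ortho substituents and deactivated by the sulfate diester and the pyranone; it needs the alkene to win over arene nucleophiles, secured by the C8 bromine, the esterified O7″ and slow addition of 4; and it needs enantioface selectivity, which rests on the catalyst alone.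

Step 12
Reactants: 16 5-(benzyloxy)-2-[4-(benzyloxy)phenyl]-8-{(2R,3S)-5,7-bis(benzyloxy)-2-[4-(benzyloxy)phenyl]-8-bromo-3,4-dihydro-2H-chromen-3-yl}-4-oxo-4H-chromen-7-yl 2,2,2-trichloroethyl sulfate
Product: 17 5-(benzyloxy)-2-[4-(benzyloxy)phenyl]-8-{(2R,3R)-5,7-bis(benzyloxy)-2-[4-(benzyloxy)phenyl]-8-bromo-4-hydroxy-3,4-dihydro-2H-chromen-3-yl}-4-oxo-4H-chromen-7-yl 2,2,2-trichloroethyl sulfate (C4 epimers; the C3 descriptor changes by priority only)
Conditions: DDQ (1.5 equiv), CH2Cl2–H2O (20:1), 0 °C to rt
Reagents that add atoms: water, O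
Why: Benzylic hydride abstraction by DDQ at C4, whose cation is stabilised by O1, O5 and O7, followed by capture by water, as in the C4 functionalisation of benzylated flavan-3-ols; the C4 configuration is irrelevant and C2 and C3 are not involved.

Step 13
Reactants: 17 5-(benzyloxy)-2-[4-(benzyloxy)phenyl]-8-{(2R,3R)-5,7-bis(benzyloxy)-2-[4-(benzyloxy)phenyl]-8-bromo-4-hydroxy-3,4-dihydro-2H-chromen-3-yl}-4-oxo-4H-chromen-7-yl 2,2,2-trichloroethyl sulfate
Product: 18 5-(benzyloxy)-2-[4-(benzyloxy)phenyl]-8-{(2R,3S)-5,7-bis(benzyloxy)-2-[4-(benzyloxy)phenyl]-8-bromo-4-oxo-3,4-dihydro-2H-chromen-3-yl}-4-oxo-4H-chromen-7-yl 2,2,2-trichloroethyl sulfate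
Conditions: Dess–Martin periodinane, NaHCO3, CH2Cl2, 0 °C to rt
Reagents that add atoms: none
Why: Dess–Martin oxidation of the secondary benzylic alcohol under bicarbonate buffer; the conditions are non-basic, and any enolisation at C3 returns the thermodynamically preferred trans isomer.

Step 14
Reactants: 18 5-(benzyloxy)-2-[4-(benzyloxy)phenyl]-8-{(2R,3S)-5,7-bis(benzyloxy)-2-[4-(benzyloxy)phenyl]-8-bromo-4-oxo-3,4-dihydro-2H-chromen-3-yl}-4-oxo-4H-chromen-7-yl 2,2,2-trichloroethyl sulfate
Product: 19 ammonium 5-(benzyloxy)-2-[4-(benzyloxy)phenyl]-8-{(2R,3S)-5,7-bis(benzyloxy)-2-[4-(benzyloxy)phenyl]-8-bromo-4-oxo-3,4-dihydro-2H-chromen-3-yl}-4-oxo-4H-chromen-7-yl sulfate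
Conditions: Zn dust, HCO2NH4, MeOH–THF, rt
Reagents that add atoms: ammonium formate, [NH4+].[O-]C=O
Why: Reductive fragmentation; zinc inserts into a C–Cl bond of the trichloroethyl group and β-elimination expels the aryl sulfate monoester as its ammonium salt near neutrality, leaving the aryl bromide, benzyl ethers and ketone alone.

Step 15
Reactants: 19 ammonium 5-(benzyloxy)-2-[4-(benzyloxy)phenyl]-8-{(2R,3S)-5,7-bis(benzyloxy)-2-[4-(benzyloxy)phenyl]-8-bromo-4-oxo-3,4-dihydro-2H-chromen-3-yl}-4-oxo-4H-chromen-7-yl sulfate
Product: 20 8-[(2R,3S)-5,7-dihydroxy-2-(4-hydroxyphenyl)-4-oxo-3,4-dihydro-2H-chromen-3-yl]-5-hydroxy-2-(4-hydroxyphenyl)-4-oxo-4H-chromen-7-yl hydrogen sulfate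
Conditions: H2 (1 atm), Pd(OH)2/C, NH4OAc (buffer), THF–MeOH, rt; then cation-exchange resin (H+ form), 0 °C, freeze-drying
Reagents that add atoms: none
Why: Hydrogenolysis of the five benzyl ethers and hydrodebromination at C8 on palladium; sulfate monoester salts are stable to hydrogenolysis, the buffer takes up the hydrogen bromide, and the neutral medium leaves C2 and C3 untouched.

## Compound list

1 | 2,4,6-trihydroxybenzaldehyde | O=Cc1c(O)cc(O)cc1O | starting material
2 | 2,4-bis(benzyloxy)-6-hydroxybenzaldehyde | O=Cc1c(O)cc(OCc2ccccc2)cc1OCc1ccccc1 | intermediate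
3 | 4,6-bis(benzyloxy)-3-bromo-2-hydroxybenzaldehyde | O=Cc1c(O)c(Br)c(OCc2ccccc2)cc1OCc1ccccc1 | intermediate
4 | 3,5-bis(benzyloxy)-2-bromo-6-(hydroxymethyl)phenol | OCc1c(O)c(Br)c(OCc2ccccc2)cc1OCc1ccccc1 | intermediate
5 | apigenin, 5,7-dihydroxy-2-(4-hydroxyphenyl)-4H-chromen-4-one | O=c1cc(-c2ccc(O)cc2)oc2cc(O)cc(O)c12 | starting material
6 | 5-hydroxy-2-(4-hydroxyphenyl)-7-(methoxymethoxy)-4H-chromen-4-one | O=c1cc(-c2ccc(O)cc2)oc2cc(OCOC)cc(O)c12 | intermediate
7 | 5-(benzyloxy)-2-[4-(benzyloxy)phenyl]-7-(methoxymethoxy)-4H-chromen-4-one | O=c1cc(-c2ccc(OCc3ccccc3)cc2)oc2cc(OCOC)cc(OCc3ccccc3)c12 | intermediate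
8 | 5-(benzyloxy)-2-[4-(benzyloxy)phenyl]-8-iodo-7-(methoxymethoxy)-4H-chromen-4-one | O=c1cc(-c2ccc(OCc3ccccc3)cc2)oc2c(I)c(OCOC)cc(OCc3ccccc3)c12 | intermediate
9 | 4-benzyloxystyrene | C=Cc1ccc(OCc2ccccc2)cc1 | starting material
10 | 5-(benzyloxy)-2-[4-(benzyloxy)phenyl]-8-[(E)-2-(4-benzyloxyphenyl)ethenyl]-7-(methoxymethoxy)-4H-chromen-4-one | O=c1cc(-c2ccc(OCc3ccccc3)cc2)oc2c(/C=C/c3ccc(OCc4ccccc4)cc3)c(OCOC)cc(OCc3ccccc3)c12 | intermediate
11 | 5-(benzyloxy)-2-[4-(benzyloxy)phenyl]-8-[(E)-2-(4-benzyloxyphenyl)ethenyl]-7-hydroxy-4H-chromen-4-one | O=c1cc(-c2ccc(OCc3ccccc3)cc2)oc2c(/C=C/c3ccc(OCc4ccccc4)cc3)c(O)cc(OCc3ccccc3)c12 | intermediate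
12 | 2,2,2-trichloroethanol | OCC(Cl)(Cl)Cl | starting material
13 | 2,2,2-trichloroethyl chlorosulfate | ClS(=O)(=O)OCC(Cl)(Cl)Cl | intermediate
14 | 5-(benzyloxy)-2-[4-(benzyloxy)phenyl]-8-[(E)-2-(4-benzyloxyphenyl)ethenyl]-4-oxo-4H-chromen-7-yl 2,2,2-trichloroethyl sulfate | O=c1cc(-c2ccc(OCc3ccccc3)cc2)oc2c(/C=C/c3ccc(OCc4ccccc4)cc3)c(OS(=O)(=O)OCC(Cl)(Cl)Cl)cc(OCc3ccccc3)c12 | intermediate
15 | 3,5-bis(benzyloxy)-2-bromo-6-methylidenecyclohexa-2,4-dien-1-one (formed in the flask, not isolated) | C=C1C(=O)C(Br)=C(OCc2ccccc2)C=C1OCc1ccccc1 | intermediate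
16 | 5-(benzyloxy)-2-[4-(benzyloxy)phenyl]-8-{(2R,3S)-5,7-bis(benzyloxy)-2-[4-(benzyloxy)phenyl]-8-bromo-3,4-dihydro-2H-chromen-3-yl}-4-oxo-4H-chromen-7-yl 2,2,2-trichloroethyl sulfate | C1c2c(OCc3ccccc3)cc(OCc3ccccc3)c(Br)c2O[C@@H](c2ccc(OCc3ccccc3)cc2)[C@@H]1c1c(OS(=O)(=O)OCC(Cl)(Cl)Cl)cc(OCc2ccccc2)c2c(=O)cc(-c3ccc(OCc4ccccc4)cc3)oc12 | intermediate
17 | 5-(benzyloxy)-2-[4-(benzyloxy)phenyl]-8-{(2R,3R)-5,7-bis(benzyloxy)-2-[4-(benzyloxy)phenyl]-8-bromo-4-hydroxy-3,4-dihydro-2H-chromen-3-yl}-4-oxo-4H-chromen-7-yl 2,2,2-trichloroethyl sulfate, mixture of C4 epimers | OC1c2c(OCc3ccccc3)cc(OCc3ccccc3)c(Br)c2O[C@@H](c2ccc(OCc3ccccc3)cc2)[C@@H]1c1c(OS(=O)(=O)OCC(Cl)(Cl)Cl)cc(OCc2ccccc2)c2c(=O)cc(-c3ccc(OCc4ccccc4)cc3)oc12 | intermediate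
18 | 5-(benzyloxy)-2-[4-(benzyloxy)phenyl]-8-{(2R,3S)-5,7-bis(benzyloxy)-2-[4-(benzyloxy)phenyl]-8-bromo-4-oxo-3,4-dihydro-2H-chromen-3-yl}-4-oxo-4H-chromen-7-yl 2,2,2-trichloroethyl sulfate | O=C1c2c(OCc3ccccc3)cc(OCc3ccccc3)c(Br)c2O[C@@H](c2ccc(OCc3ccccc3)cc2)[C@@H]1c1c(OS(=O)(=O)OCC(Cl)(Cl)Cl)cc(OCc2ccccc2)c2c(=O)cc(-c3ccc(OCc4ccccc4)cc3)oc12 | intermediate
19 | ammonium 5-(benzyloxy)-2-[4-(benzyloxy)phenyl]-8-{(2R,3S)-5,7-bis(benzyloxy)-2-[4-(benzyloxy)phenyl]-8-bromo-4-oxo-3,4-dihydro-2H-chromen-3-yl}-4-oxo-4H-chromen-7-yl sulfate | O=C1c2c(OCc3ccccc3)cc(OCc3ccccc3)c(Br)c2O[C@@H](c2ccc(OCc3ccccc3)cc2)[C@@H]1c1c(OS(=O)(=O)[O-])cc(OCc2ccccc2)c2c(=O)cc(-c3ccc(OCc4ccccc4)cc3)oc12.[NH4+] | intermediate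
20 | 8-[(2R,3S)-5,7-dihydroxy-2-(4-hydroxyphenyl)-4-oxo-3,4-dihydro-2H-chromen-3-yl]-5-hydroxy-2-(4-hydroxyphenyl)-4-oxo-4H-chromen-7-yl hydrogen sulfate | O=C1c2c(O)cc(O)cc2O[C@@H](c2ccc(O)cc2)[C@@H]1c1c(OS(=O)(=O)O)cc(O)c2c(=O)cc(-c3ccc(O)cc3)oc12 | target

## Step count and least certain steps

Total: 15 steps. Longest linear sequence: 11 steps, from apigenin 5 to 20 (steps 4–8 and 10–15). The ring A branch (steps 1–3) and the reagent branch (step 9) join at steps 11 and 10.

**Step 11 (key step, proposed new method).**
- Most likely failures: poor facial selectivity, because the alkene offers the acid no hydrogen-bond donor; slow C–C bond formation at the hindered, twisted alkene carbon, so that the methide is lost to dimerisation or to substitution at the one open ring A position of 4 or of the product; and sequestration of the acid by the basic pyranone carbonyl.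
- Fallback (known chemistry), from 4 and 14 back to 16: the chiral acid is replaced by achiral diphenyl phosphate, which can be used at higher loading since no induction is asked of it, in the established acid-catalysed cycloaddition of methides with aryl alkenes. The trans cycloadduct then forms as the racemate, that is 16 together with its (2S,3R) enantiomer F1. The two are separated by preparative chromatography on a polysaccharide chiral stationary phase, and 16 continues at step 12.

**Step 4.**
- Most likely failure: incomplete site selectivity, with alkylation at O4‴ competing with O7″ and leading to the diether.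
- Fallback, from 5 back to 6: apigenin is peracetylated (Ac2O, pyridine) to apigenin triacetate F2. The 7-acetate alone is removed by thiophenol and imidazole in N-methylpyrrolidone, the known selective 7-deacylation of flavonoid peracetates, to give 4‴,5″-di-O-acetylapigenin F3. The free 7-hydroxyl is protected (MOMCl, iPr2NEt) to give the 7-O-methoxymethyl diacetate F4. Methanolysis (K2CO3 cat., MeOH) then returns 6.

**Step 7.**
- Most likely failure: slow alkene insertion at the di-ortho-substituted arylpalladium iodide, followed by reductive loss of iodine or arylation at the internal alkene carbon.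
- Fallback, from 9 and 8 back to 10: cross-metathesis of 9 with vinylboronic acid pinacol ester under the second-generation Grubbs catalyst RuCl2(=CHPh)(PCy3)(H2IMes) gives pinacol (E)-2-(4-benzyloxyphenyl)ethenylboronate F5. Suzuki–Miyaura coupling of F5 with 8 (PdCl2(dppf), K3PO4, dioxane–water) gives 10 with the alkene geometry fixed beforehand.

**Step 12.**
- Most likely failure: hydride abstraction from C2–H, which is activated by O1 and the para-benzyloxyphenyl ring, in competition with C4–H, followed by chromene formation and loss of both stereocentres; oxidative cleavage of a benzyl ether is a lesser risk.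
- Fallback, from 3 and 14 back to 17: the C4 oxygen is brought in with the methide. Aldehyde 3 and trimethyl orthoformate give dimethyl acetal F6. Under the acid conditions established in step 11, F6 loses methanol to the methoxy-substituted methide F7. F7 adds to 14 in the same sense and gives 4-methoxyflavan F8 as C4 epimers. Mild aqueous acid (TsOH cat., acetone–water) exchanges the methoxy group for hydroxyl and returns 17. The price is that enantiocontrol must be re-established for the substituted methide or replaced by resolution.

## Further compounds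

F1 | step 11 | (2S,3R) enantiomer of 16, formed beside 16 in the racemic cycloaddition | C1c2c(OCc3ccccc3)cc(OCc3ccccc3)c(Br)c2O[C@H](c2ccc(OCc3ccccc3)cc2)[C@H]1c1c(OS(=O)(=O)OCC(Cl)(Cl)Cl)cc(OCc2ccccc2)c2c(=O)cc(-c3ccc(OCc4ccccc4)cc3)oc12
F2 | step 4 | apigenin triacetate | O=c1cc(-c2ccc(OC(C)=O)cc2)oc2cc(OC(C)=O)cc(OC(C)=O)c12
F3 | step 4 | 4‴,5″-di-O-acetylapigenin (7-hydroxyl free) | O=c1cc(-c2ccc(OC(C)=O)cc2)oc2cc(O)cc(OC(C)=O)c12
F4 | step 4 | 4‴,5″-di-O-acetyl-7″-O-(methoxymethyl)apigenin | O=c1cc(-c2ccc(OC(C)=O)cc2)oc2cc(OCOC)cc(OC(C)=O)c12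
F5 | step 7 | pinacol (E)-2-(4-benzyloxyphenyl)ethenylboronate | CC1(C)OB(/C=C/c2ccc(OCc3ccccc3)cc2)OC1(C)C
F6 | step 12 | 3,5-bis(benzyloxy)-2-bromo-6-(dimethoxymethyl)phenol | COC(OC)c1c(O)c(Br)c(OCc2ccccc2)cc1OCc1ccccc1
F7 | step 12 | 3,5-bis(benzyloxy)-2-bromo-6-(methoxymethylidene)cyclohexa-2,4-dien-1-one | COC=C1C(=O)C(Br)=C(OCc2ccccc2)C=C1OCc1ccccc1
F8 | step 12 | 4-methoxy analogue of 17 (methyl ether at C4, C4 epimers, C2 and C3 as in 16) | COC1c2c(OCc3ccccc3)cc(OCc3ccccc3)c(Br)c2O[C@@H](c2ccc(OCc3ccccc3)cc2)[C@@H]1c1c(OS(=O)(=O)OCC(Cl)(Cl)Cl)cc(OCc2ccccc2)c2c(=O)cc(-c3ccc(OCc4ccccc4)cc3)oc12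
A1 | alternative 1 | pinacol (Z)-3-(tert-butyldimethylsilyloxy)prop-1-enylboronate | CC1(C)OB(/C=C\CO[Si](C)(C)C(C)(C)C)OC1(C)C
A2 | alternative 1 | 4-benzyloxyphenyllithium | [Li]c1ccc(OCc2ccccc2)cc1
A3 | alternative 1 | 5-(benzyloxy)-2-[4-(benzyloxy)phenyl]-8-bromo-7-(triisopropylsilyloxy)-4H-chromen-4-one | O=c1cc(-c2ccc(OCc3ccccc3)cc2)oc2c(Br)c(O[Si](C(C)C)(C(C)C)C(C)C)cc(OCc3ccccc3)c12
A4 | alternative 1 | secondary pinacol boronate with ring B on C2 and the flavone on C3, target configuration at both carbons | CC1(C)OB(OC1(C)C)[C@@H](c1ccc(OCc2ccccc2)cc1)[C@H](c1c(O[Si](C(C)C)(C(C)C)C(C)C)cc(OCc2ccccc2)c2c(=O)cc(-c3ccc(OCc4ccccc4)cc3)oc12)CO[Si](C)(C)C(C)(C)C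
A5 | alternative 2 | 3-{3-[4-(benzyloxy)phenyl]-3-hydroxy-2-[5-(benzyloxy)-2-(4-benzyloxyphenyl)-7-(methoxymethoxy)-4-oxo-4H-chromen-8-yl]propanoyl}oxazolidin-2-one, target configuration at both carbons | O[C@@H](c1ccc(OCc2ccccc2)cc1)[C@@H](C(=O)N1CCOC1=O)c1c(OCOC)cc(OCc2ccccc2)c2c(=O)cc(-c3ccc(OCc4ccccc4)cc3)oc12
A6 | alternative 2 | 3,5-bis(benzyloxy)-2-(trimethylsilyl)phenyl trifluoromethanesulfonate | C[Si](C)(C)c1c(OCc2ccccc2)cc(OCc2ccccc2)cc1OS(=O)(=O)C(F)(F)F
A7 | alternative 2 | pentabenzyl flavanone–flavone with a methoxymethyl ether on O7″ | O=C1c2c(OCc3ccccc3)cc(OCc3ccccc3)cc2O[C@@H](c2ccc(OCc3ccccc3)cc2)[C@@H]1c1c(OCOC)cc(OCc2ccccc2)c2c(=O)cc(-c3ccc(OCc4ccccc4)cc3)oc12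
A8 | alternative 3 | methyl 4-{2-[4-(benzyloxy)phenyl]-3-[5-(benzyloxy)-2-(4-benzyloxyphenyl)-7-(methoxymethoxy)-4-oxo-4H-chromen-8-yl]-4-oxo-3,4-dihydro-2H-pyran-6-yl}-3-oxobutanoate, target configuration at both carbons | O=C1C=C(CC(=O)CC(=O)OC)O[C@@H](c2ccc(OCc3ccccc3)cc2)[C@@H]1c1c(OCOC)cc(OCc2ccccc2)c2c(=O)cc(-c3ccc(OCc4ccccc4)cc3)oc12
A9 | alternative 3 | flavanone–flavone with free O5 and O7 on ring A and a methoxymethyl ether on O7″ | O=C1c2c(O)cc(O)cc2O[C@@H](c2ccc(OCc3ccccc3)cc2)[C@@H]1c1c(OCOC)cc(OCc2ccccc2)c2c(=O)cc(-c3ccc(OCc4ccccc4)cc3)oc12
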